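## Retrosynthetic overview
1. The Z-cinnamate comes from the C4 alcohol and phenylpropiolic acid (ester, then semihydrogenation). The 3-oxobutyl chain comes from an exo C7 carbaldehyde (Wittig, then conjugate reduction).
2. The C7 aldehyde comes from a 7,7-dibromonorcarane, made from CBr2 and an all-cis 2,4-bis(silyloxy)-3-isopropyl-6-methylcyclohexene. The three-membered ring is formed second, anti to the three cis groups.
3. The cyclohexene comes from an acyclic 1,7-diene-3,5-diol by ring-closing metathesis, so the six-membered ring is formed first. C2 is then corrected by MnO2 oxidation and face-selective hydride reduction.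
4. The diene diol comes from a β-hydroxy ketone (a 1,3-anti directed reduction sets C4), made from a Weinreb amide and methallyl Grignard reagent.
5. The key C2–C3 bond is made by an intermolecular Evans syn aldol of the N-isovaleryl oxazolidinone with acrolein, which fixes the absolute configuration at C3.

Locants: C1–C7 are the bicyclo[4.1.0]heptane atoms of the target. C1 is the cyclopropane CH next to carbinol C2, C3 is CH–iPr, C4 is CH–O-acyl, C5 is CH2, C6 is C–CH3, and C7 is the CH bearing chain C8–C11. The text uses these labels for the same atoms in all earlier compounds, and the bicyclic names use them as locants.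

Assumption: bases, hydrides, silylating agents and catalysts are commercial and are not numbered; every compound that puts carbon into the target is numbered.

## Route

Step 1
Reactants: 1 (S)-4-benzyl-1,3-oxazolidin-2-one; 2 3-methylbutanoyl chloride
Product: 4 (S)-4-benzyl-3-(3-methylbutanoyl)-1,3-oxazolidin-2-one, via lithium oxazolidinide 3 (not isolated)
Conditions: n-BuLi, THF, −78 °C; then 2, −78 → 0 °C
Reagents that add atoms: 3-methylbutanoyl chloride (2), CC(C)CC(=O)Cl
Why: N-acylation of the lithiated Evans auxiliary by the acid chloride is a clean nucleophilic acyl substitution that touches no stereocentre.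

Step 2
Reactants: 4 (S)-4-benzyl-3-(3-methylbutanoyl)-1,3-oxazolidin-2-one; 5 acrolein
Product: 8 (S)-4-benzyl-3-[(2S,3R)-3-hydroxy-2-(propan-2-yl)pent-4-enoyl]-1,3-oxazolidin-2-one, via Z-dibutylboron enolate 6 (not isolated), via dibutylboron aldolate 7 (not isolated)
Conditions: Bu2BOTf, Et3N, CH2Cl2, −78 → 0 °C; 5, −78 → 0 °C; pH 7 buffer, MeOH, 30% H2O2, 0 °C
Reagents that add atoms: acrolein (5), C=CC=O
Why: In this Evans syn aldol reaction the Z boron enolate adds to acrolein through a Zimmerman–Traxler chair on the face away from the benzyl group, which forms the C2–C3 bond, sets the isopropyl centre C3 in its final geometry and gives a syn C2 carbinol that serves only as a stereochemical relay.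

Step 3
Reactants: 8 aldol adduct
Product: 9 (2S,3R)-3-hydroxy-N-methoxy-N-methyl-2-(propan-2-yl)pent-4-enamide
Conditions: MeONHMe·HCl, AlMe3, CH2Cl2, 0 °C → rt; aq KNa tartrate
Reagents that add atoms: N,O-dimethylhydroxylamine hydrochloride, CNOC.Cl
Why: Aluminium amide transamination (Weinreb amide synthesis) is assisted by the free β-hydroxyl group, releases the auxiliary for reuse and leaves C2 and C3 untouched.

Step 4
Reactants: 9 Weinreb amide; 10 2-methylallylmagnesium chloride
Product: 11 (5S,6R)-6-hydroxy-2-methyl-5-(propan-2-yl)octa-1,7-dien-4-one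
Conditions: 10 (3.5 equiv), THF, −78 → −20 °C; cold sat. aq NH4Cl
Reagents that add atoms: 2-methylallylmagnesium chloride (10), CC(=C)C[Mg]Cl
Why: In this Weinreb ketone synthesis the reactive allylic Grignard reagent acylates at the hindered amide without a second addition, and the cold buffered quench keeps the 1,1-disubstituted alkene out of conjugation and C3 unepimerised.

Step 5
Reactants: 11 β-hydroxy ketone
Product: 12 (3R,4R,5R)-7-methyl-4-(propan-2-yl)octa-1,7-diene-3,5-diol
Conditions: Me4NBH(OAc)3, MeCN/AcOH (1:1), −30 °C; aq KNa tartrate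
Reagents that add atoms: none
Why: In the Evans–Saksena directed reduction the C2 oxygen binds boron and hydride is delivered inside a chair, which gives the 1,3-anti diol and sets C4 (R) anti to the isopropyl group in the zigzag chain and therefore cis to it in the ring.

Step 6
Reactants: 12 diene diol
Product: 13 (1R,2R,3R)-5-methyl-2-(propan-2-yl)cyclohex-4-ene-1,3-diol
Conditions: second-generation Grubbs catalyst RuCl2(=CHPh)(PCy3)(H2IMes) (3 mol %), CH2Cl2 (0.01 M), 40 °C
Reagents that add atoms: none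
Why: Ring-closing metathesis of the vinyl and the 1,1-disubstituted alkene closes the six-membered ring as the trisubstituted C1=C6 cyclohexene with loss of ethene and no change at C2, C3 or C4.

Step 7
Reactants: 13 cyclohexenediol
Product: 14 (5R,6R)-5-hydroxy-3-methyl-6-(propan-2-yl)cyclohex-2-en-1-one
Conditions: activated MnO2 (20 equiv), CH2Cl2, rt
Reagents that add atoms: none
Why: Allylic oxidation by MnO2 takes only the pseudo-equatorial allylic C2 alcohol, which differentiates the two hydroxyl groups and erases the relay centre under neutral conditions that do not trigger β-elimination.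

Step 8
Reactants: 14 hydroxy enone
Product: 15 (5R,6R)-3-methyl-6-(propan-2-yl)-5-(triethylsilyloxy)cyclohex-2-en-1-one
Conditions: Et3SiOTf, 2,6-lutidine, CH2Cl2, −78 °C
Reagents that add atoms: triethylsilyl trifluoromethanesulfonate, CC[Si](CC)(CC)OS(=O)(=O)C(F)(F)F
Why: Silyl triflate O-silylation with a hindered pyridine base is fast at low temperature and too weakly basic to enolise the ketone, so the elimination-prone aldol unit is capped with C3 and C4 intact.

Step 9
Reactants: 15 silyloxy enone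
Product: 16 (1S,5R,6S)-3-methyl-6-(propan-2-yl)-5-(triethylsilyloxy)cyclohex-2-en-1-ol (all-cis)
Conditions: i-Bu2AlH, toluene, −78 °C; aq KNa tartrate
Reagents that add atoms: none
Why: The 1,2-reduction of the enone by the aluminium hydride takes place on the ring face opposite to the cis isopropyl and silyloxy groups in either half-chair, which sets C2 (S) with the hydroxyl cis to both.

Step 10
Reactants: 16 allylic alcohol
Product: 17 tert-butyl(dimethyl){[(1S,5R,6R)-3-methyl-6-(propan-2-yl)-5-(triethylsilyloxy)cyclohex-2-en-1-yl]oxy}silane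
Conditions: t-BuMe2SiOTf, 2,6-lutidine, CH2Cl2, 0 °C
Reagents that add atoms: tert-butyldimethylsilyl trifluoromethanesulfonate, CC(C)(C)[Si](C)(C)OS(=O)(=O)C(F)(F)F
Why: Silyl triflate O-silylation protects the hindered allylic alcohol without an alkoxide stage, which avoids silyl migration from O4 and ionisation of the allylic position.

Step 11
Reactants: 17 bis(silyl ether); 18 bromoform
Product: 20 (1R,2R,3R,4R,6R)-7,7-dibromo-2-(tert-butyldimethylsilyloxy)-6-methyl-3-(propan-2-yl)-4-(triethylsilyloxy)bicyclo[4.1.0]heptane, via dibromocarbene 19 (not isolated)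
Conditions: 18 (4 equiv), t-BuOK (5 equiv), pentane, −10 °C → rt
Reagents that add atoms: bromoform (18), BrC(Br)Br
Why: The Doering–Hoffmann dibromocarbene [2+1] cycloaddition to the trisubstituted alkene is stereospecifically cis and comes from the face opposite to O2, isopropyl and O4, which sets the ring-fusion centres C1 and C6 with the cyclopropane anti to all three groups.

Step 12
Reactants: 20 dibromocyclopropane
Product: 21 (1R,2R,3R,4R,6R)-7-bromo-2-(tert-butyldimethylsilyloxy)-6-methyl-3-(propan-2-yl)-4-(triethylsilyloxy)bicyclo[4.1.0]heptane (C7 epimer mixture)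
Conditions: Bu3SnH (1.1 equiv), AIBN (cat.), toluene, 60 °C
Reagents that add atoms: none
Why: Radical chain hydrodebromination with one equivalent of tin hydride removes a single bromine because the second C–Br bond reacts far more slowly, and the C7 epimer ratio is irrelevant since C7 is corrected in step 14.

Step 13
Reactants: 21 monobromide; 22 N,N-dimethylformamide
Product: 24 (1R,2S,3R,4R,6R)-2-(tert-butyldimethylsilyloxy)-6-methyl-3-(propan-2-yl)-4-(triethylsilyloxy)bicyclo[4.1.0]heptane-7-carbaldehyde (C7 epimer mixture), via 7-lithio cyclopropane 23 (not isolated)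
Conditions: t-BuLi (2.2 equiv), Et2O, −78 °C; 22, −78 → 0 °C; aq NH4Cl
Reagents that add atoms: N,N-dimethylformamide (22), CN(C)C=O
Why: Bromine–lithium exchange gives a cyclopropyllithium that is formylated by the formamide (Bouveault aldehyde synthesis), while both silyl ethers are inert at −78 °C.

Step 14
Reactants: 24 aldehyde epimer mixture
Product: 25 (1R,2S,3R,4R,6R,7R)-2-(tert-butyldimethylsilyloxy)-6-methyl-3-(propan-2-yl)-4-(triethylsilyloxy)bicyclo[4.1.0]heptane-7-carbaldehyde (7-exo)
Conditions: NaOMe (0.2 equiv), MeOH/THF, rt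
Reagents that add atoms: none
Why: Base-catalysed epimerisation by reversible deprotonation at C7 drains the endo isomer, whose formyl group is cis to both C2 and C5, into the less crowded exo aldehyde and so sets C7 (R) under thermodynamic control.

Step 15
Reactants: 25 exo aldehyde; 26 1-(triphenyl-λ5-phosphanylidene)propan-2-one
Product: 27 (E)-4-[(1R,2S,3R,4R,6S,7R)-2-(tert-butyldimethylsilyloxy)-6-methyl-3-(propan-2-yl)-4-(triethylsilyloxy)bicyclo[4.1.0]heptan-7-yl]but-3-en-2-one
Conditions: 26 (2 equiv), toluene, 90 °C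
Reagents that add atoms: 1-(triphenyl-λ5-phosphanylidene)propan-2-one (26), CC(=O)C=P(c1ccccc1)(c1ccccc1)c1ccccc1
Why: Wittig olefination with the stabilised ylide is neutral, gives the E enone and does not disturb the C7 centre.

Step 16
Reactants: 27 enone
Product: 28 4-[(1R,2S,3R,4R,6S,7R)-2-(tert-butyldimethylsilyloxy)-6-methyl-3-(propan-2-yl)-4-(triethylsilyloxy)bicyclo[4.1.0]heptan-7-yl]butan-2-one
Conditions: [(Ph3P)CuH]6 (0.5 equiv), H2O (5 equiv), toluene, rt
Reagents that add atoms: none
Why: Conjugate reduction by the phosphine copper hydride (Stryker reduction) is a polar hydrocupration that saturates the enone chemoselectively without opening the adjacent cyclopropane or reducing the ketone.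

Step 17
Reactants: 28 ketone
Product: 29 4-[(1R,2S,3R,4R,6S,7R)-2-(tert-butyldimethylsilyloxy)-4-hydroxy-6-methyl-3-(propan-2-yl)bicyclo[4.1.0]heptan-7-yl]butan-2-one
Conditions: HF·pyridine, pyridine, THF, 0 °C
Reagents that add atoms: none
Why: Buffered fluoride desilylation cleaves the triethylsilyl ether much faster than the tert-butyldimethylsilyl ether, which frees only O4.

Step 18
Reactants: 30 3-phenylprop-2-ynoic acid
Product: 31 3-phenylprop-2-ynoyl chloride
Conditions: (COCl)2, DMF (cat.), CH2Cl2, 0 °C → rt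
Reagents that add atoms: oxalyl chloride, ClC(=O)C(=O)Cl
Why: Acid chloride formation with oxalyl chloride under formamide catalysis avoids the symmetric anhydride, which is prone to self-cycloaddition.

Step 19
Reactants: 29 C4 alcohol; 31 3-phenylprop-2-ynoyl chloride
Product: 32 (1R,2S,3R,4R,6S,7R)-2-(tert-butyldimethylsilyloxy)-6-methyl-7-(3-oxobutyl)-3-(propan-2-yl)bicyclo[4.1.0]heptan-4-yl 3-phenylprop-2-ynoate
Conditions: 31 (2 equiv), Et3N, DMAP (0.2 equiv), CH2Cl2, 0 °C → rt
Reagents that add atoms: 3-phenylprop-2-ynoyl chloride (31), ClC(=O)C#Cc1ccccc1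
Why: DMAP-catalysed acylation with the slim and reactive alkynoyl chloride esterifies the hindered C4 alcohol with retention because the C4–O bond is not touched.

Step 20
Reactants: 32 alkynoate
Product: 33 (1R,2S,3R,4R,6S,7R)-2-(tert-butyldimethylsilyloxy)-6-methyl-7-(3-oxobutyl)-3-(propan-2-yl)bicyclo[4.1.0]heptan-4-yl (Z)-3-phenylprop-2-enoate
Conditions: H2 (1 atm), Pd/CaCO3 poisoned with Pb(OAc)2, quinoline, EtOAc, rt, stopped after 1 equiv H2
Reagents that add atoms: none
Why: Lindlar semihydrogenation adds hydrogen syn to the alkyne on the poisoned palladium surface and gives the Z alkene, while ketone, cyclopropane and silyl ether are inert.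

Step 21
Reactants: 33 silyl-protected Z-cinnamate
Product: 34 (1R,2S,3S,4R,6S,7R)-2-hydroxy-6-methyl-7-(3-oxobutyl)-3-(propan-2-yl)bicyclo[4.1.0]heptan-4-yl (Z)-3-phenylprop-2-enoate (CNP0217452.3)
Conditions: HF·pyridine, THF, 0 °C → rt
Reagents that add atoms: none
Why: Fluoride-mediated desilylation under mildly acidic conditions frees the C2 hydroxyl without acyl migration to O2, Z to E isomerisation or ionisation of the cyclopropyl carbinol.

## Compound list
1 | (S)-4-benzyl-1,3-oxazolidin-2-one | O=C1N[C@@H](Cc2ccccc2)CO1 | starting material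
2 | 3-methylbutanoyl chloride | CC(C)CC(=O)Cl | starting material
3 | lithium oxazolidinide of 1 (not isolated) | [Li]N1[C@@H](Cc2ccccc2)COC1=O | intermediate
4 | (S)-4-benzyl-3-(3-methylbutanoyl)-1,3-oxazolidin-2-one | CC(C)CC(=O)N1[C@@H](Cc2ccccc2)COC1=O | intermediate
5 | acrolein | C=CC=O | starting material
6 | Z-dibutylboron enolate of 4 (not isolated) | CC(C)/C=C(\OB(CCCC)CCCC)N1[C@@H](Cc2ccccc2)COC1=O | intermediate
7 | dibutylboron aldolate (not isolated) | C=C[C@@H](OB(CCCC)CCCC)[C@H](C(C)C)C(=O)N1[C@@H](Cc2ccccc2)COC1=O | intermediate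
8 | (S)-4-benzyl-3-[(2S,3R)-3-hydroxy-2-(propan-2-yl)pent-4-enoyl]-1,3-oxazolidin-2-one | C=C[C@@H](O)[C@H](C(C)C)C(=O)N1[C@@H](Cc2ccccc2)COC1=O | intermediate
9 | (2S,3R)-3-hydroxy-N-methoxy-N-methyl-2-(propan-2-yl)pent-4-enamide | C=C[C@@H](O)[C@H](C(C)C)C(=O)N(C)OC | intermediate
10 | 2-methylallylmagnesium chloride | CC(=C)C[Mg]Cl | starting material
11 | (5S,6R)-6-hydroxy-2-methyl-5-(propan-2-yl)octa-1,7-dien-4-one | C=C[C@@H](O)[C@H](C(C)C)C(=O)CC(C)=C | intermediate
12 | (3R,4R,5R)-7-methyl-4-(propan-2-yl)octa-1,7-diene-3,5-diol | C=C[C@@H](O)[C@H](C(C)C)[C@H](O)CC(C)=C | intermediate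
13 | (1R,2R,3R)-5-methyl-2-(propan-2-yl)cyclohex-4-ene-1,3-diol | CC1=C[C@@H](O)[C@H](C(C)C)[C@H](O)C1 | intermediate
14 | (5R,6R)-5-hydroxy-3-methyl-6-(propan-2-yl)cyclohex-2-en-1-one | CC1=CC(=O)[C@H](C(C)C)[C@H](O)C1 | intermediate
15 | (5R,6R)-3-methyl-6-(propan-2-yl)-5-(triethylsilyloxy)cyclohex-2-en-1-one | CC1=CC(=O)[C@H](C(C)C)[C@H](O[Si](CC)(CC)CC)C1 | intermediate
16 | (1S,5R,6S)-3-methyl-6-(propan-2-yl)-5-(triethylsilyloxy)cyclohex-2-en-1-ol | CC1=C[C@H](O)[C@H](C(C)C)[C@H](O[Si](CC)(CC)CC)C1 | intermediate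
17 | tert-butyl(dimethyl){[(1S,5R,6R)-3-methyl-6-(propan-2-yl)-5-(triethylsilyloxy)cyclohex-2-en-1-yl]oxy}silane | CC1=C[C@H](O[Si](C)(C)C(C)(C)C)[C@H](C(C)C)[C@H](O[Si](CC)(CC)CC)C1 | intermediate
18 | bromoform | BrC(Br)Br | starting material
19 | dibromocarbene (not isolated) | Br[C]Br | intermediate
20 | (1R,2R,3R,4R,6R)-7,7-dibromo-2-(tert-butyldimethylsilyloxy)-6-methyl-3-(propan-2-yl)-4-(triethylsilyloxy)bicyclo[4.1.0]heptane | BrC1(Br)[C@H]2[C@H](O[Si](C)(C)C(C)(C)C)[C@H](C(C)C)[C@H](O[Si](CC)(CC)CC)C[C@]21C | intermediate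
21 | (1R,2R,3R,4R,6R)-7-bromo analogue of 20, C7 epimer mixture | BrC1[C@H]2[C@H](O[Si](C)(C)C(C)(C)C)[C@H](C(C)C)[C@H](O[Si](CC)(CC)CC)C[C@]21C | intermediate
22 | N,N-dimethylformamide | CN(C)C=O | starting material
23 | 7-lithio cyclopropane from 21 (not isolated) | [Li]C1[C@H]2[C@H](O[Si](C)(C)C(C)(C)C)[C@H](C(C)C)[C@H](O[Si](CC)(CC)CC)C[C@]21C | intermediate
24 | (1R,2S,3R,4R,6R)-2-(tert-butyldimethylsilyloxy)-6-methyl-3-(propan-2-yl)-4-(triethylsilyloxy)bicyclo[4.1.0]heptane-7-carbaldehyde, C7 epimer mixture | O=CC1[C@H]2[C@H](O[Si](C)(C)C(C)(C)C)[C@H](C(C)C)[C@H](O[Si](CC)(CC)CC)C[C@]21C | intermediate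
25 | (1R,2S,3R,4R,6R,7R)-7-exo-carbaldehyde | O=C[C@@H]1[C@H]2[C@H](O[Si](C)(C)C(C)(C)C)[C@H](C(C)C)[C@H](O[Si](CC)(CC)CC)C[C@]21C | intermediate
26 | 1-(triphenyl-λ5-phosphanylidene)propan-2-one | CC(=O)C=P(c1ccccc1)(c1ccccc1)c1ccccc1 | starting material
27 | (E)-4-[(1R,2S,3R,4R,6S,7R)-2-(tert-butyldimethylsilyloxy)-6-methyl-3-(propan-2-yl)-4-(triethylsilyloxy)bicyclo[4.1.0]heptan-7-yl]but-3-en-2-one | CC(=O)/C=C/[C@@H]1[C@H]2[C@H](O[Si](C)(C)C(C)(C)C)[C@H](C(C)C)[C@H](O[Si](CC)(CC)CC)C[C@]21C | intermediate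
28 | 4-[(1R,2S,3R,4R,6S,7R)-2-(tert-butyldimethylsilyloxy)-6-methyl-3-(propan-2-yl)-4-(triethylsilyloxy)bicyclo[4.1.0]heptan-7-yl]butan-2-one | CC(=O)CC[C@@H]1[C@H]2[C@H](O[Si](C)(C)C(C)(C)C)[C@H](C(C)C)[C@H](O[Si](CC)(CC)CC)C[C@]21C | intermediate
29 | 4-[(1R,2S,3R,4R,6S,7R)-2-(tert-butyldimethylsilyloxy)-4-hydroxy-6-methyl-3-(propan-2-yl)bicyclo[4.1.0]heptan-7-yl]butan-2-one | CC(=O)CC[C@@H]1[C@H]2[C@H](O[Si](C)(C)C(C)(C)C)[C@H](C(C)C)[C@H](O)C[C@]21C | intermediate
30 | 3-phenylprop-2-ynoic acid | OC(=O)C#Cc1ccccc1 | starting material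
31 | 3-phenylprop-2-ynoyl chloride | ClC(=O)C#Cc1ccccc1 | intermediate
32 | (1R,2S,3R,4R,6S,7R)-2-(tert-butyldimethylsilyloxy)-6-methyl-7-(3-oxobutyl)-3-(propan-2-yl)bicyclo[4.1.0]heptan-4-yl 3-phenylprop-2-ynoate | CC(=O)CC[C@@H]1[C@H]2[C@H](O[Si](C)(C)C(C)(C)C)[C@H](C(C)C)[C@H](OC(=O)C#Cc3ccccc3)C[C@]21C | intermediate
33 | (1R,2S,3R,4R,6S,7R)-2-(tert-butyldimethylsilyloxy)-6-methyl-7-(3-oxobutyl)-3-(propan-2-yl)bicyclo[4.1.0]heptan-4-yl (Z)-3-phenylprop-2-enoate | CC(=O)CC[C@@H]1[C@H]2[C@H](O[Si](C)(C)C(C)(C)C)[C@H](C(C)C)[C@H](OC(=O)/C=C\c3ccccc3)C[C@]21C | intermediate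
34 | (1R,2S,3S,4R,6S,7R)-2-hydroxy-6-methyl-7-(3-oxobutyl)-3-(propan-2-yl)bicyclo[4.1.0]heptan-4-yl (Z)-3-phenylprop-2-enoate | CC(=O)CC[C@@H]1[C@H]2[C@H](O)[C@H](C(C)C)[C@H](OC(=O)/C=C\c3ccccc3)C[C@]21C | target

## Step count and risks
Total step count: 21. Longest linear sequence: 20 (steps 1–17 and 19–21; step 18 is a one-step side branch).

**Risk 1 is step 4.**
- Ketone 11 is both β,γ-unsaturated and a β-hydroxy ketone, so it can slip into conjugation or undergo retro-aldol cleavage during addition or work-up.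
- The fallback gives up the acylation/reduction logic and forms C4–C5 by a chelation-controlled carbonyl allylation. It sets out from 9.
- 4-Methoxybenzyl trichloroacetimidate with catalytic Sc(OTf)3 gives (2S,3R)-N-methoxy-3-[(4-methoxybenzyl)oxy]-N-methyl-2-(propan-2-yl)pent-4-enamide F1.
- i-Bu2AlH at −78 °C then gives (2S,3R)-3-[(4-methoxybenzyl)oxy]-2-(propan-2-yl)pent-4-enal F2.
- Tributyl(2-methylallyl)stannane with MgBr2·OEt2 in CH2Cl2 attacks the six-membered magnesium chelate of the aldehyde and ether oxygens. Attack comes from the face opposite to the vinyl and isopropyl groups, which lie cis on that chelate.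
- The product is (4R,5R,6R)-6-[(4-methoxybenzyl)oxy]-2-methyl-5-(propan-2-yl)octa-1,7-dien-4-ol F3, with the same anti-Felkin, 1,3-anti C4 configuration as 12.
- DDQ in wet CH2Cl2 removes the benzyl ether, and the sequence comes back to the route at 12.

**Risk 2 is step 7.**
- The free cis β-hydroxy enone 14 is one dehydration and one tautomerisation away from thymol, and it may aromatise on the MnO2 surface or during step 8.
- The fallback differentiates the two oxygens before the ring is made and oxidises only after O4 is capped. It sets out from 11.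
- SmI2 (0.3 equiv) and benzaldehyde in THF at −10 °C (Evans–Tishchenko reduction) give (3R,4R,5R)-5-hydroxy-7-methyl-4-(propan-2-yl)octa-1,7-dien-3-yl benzoate F4. This compound has the same C4 configuration as 12 and O2 is already blocked.
- Et3SiOTf/2,6-lutidine gives (3R,4S,5R)-7-methyl-4-(propan-2-yl)-5-(triethylsilyloxy)octa-1,7-dien-3-yl benzoate F5.
- The second-generation Grubbs catalyst closes the ring to (1R,5R,6S)-3-methyl-6-(propan-2-yl)-5-(triethylsilyloxy)cyclohex-2-en-1-yl benzoate F6.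
- i-Bu2AlH at −78 °C removes the benzoate to give (1R,5R,6S)-3-methyl-6-(propan-2-yl)-5-(triethylsilyloxy)cyclohex-2-en-1-ol F7.
- Dess–Martin periodinane buffered with NaHCO3 oxidises the allylic alcohol, and the sequence comes back to the route at 15.

**Risk 3 is step 11.**
- The alkene of 17 is flanked by a bulky allylic silyl ether that also deactivates it inductively. Conversion with dibromocarbene may therefore be poor, and two further steps depend on the halides.
- The fallback replaces the dihalocarbene and halogen–metal exchange chemistry with a metal carbenoid that brings the carbonyl carbon along. It sets out from 17.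
- Slow addition of ethyl diazoacetate with Rh2(OAc)4 (1 mol %) in CH2Cl2 cyclopropanates the same open face.
- The product is ethyl (1R,2S,3R,4R,6R)-2-(tert-butyldimethylsilyloxy)-6-methyl-3-(propan-2-yl)-4-(triethylsilyloxy)bicyclo[4.1.0]heptane-7-carboxylate F8 as a C7 epimer mixture.
- LiAlH4 in Et2O gives [(1R,2S,3R,4R,6S)-2-(tert-butyldimethylsilyloxy)-6-methyl-3-(propan-2-yl)-4-(triethylsilyloxy)bicyclo[4.1.0]heptan-7-yl]methanol F9.
- Dess–Martin periodinane then gives the aldehyde mixture, so the sequence comes back to the route at 24, just before the equilibration of step 14.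

## Further compounds
F1 | step 4 | (2S,3R)-N-methoxy-3-[(4-methoxybenzyl)oxy]-N-methyl-2-(propan-2-yl)pent-4-enamide | C=C[C@@H](OCc1ccc(OC)cc1)[C@H](C(C)C)C(=O)N(C)OC
F2 | step 4 | (2S,3R)-3-[(4-methoxybenzyl)oxy]-2-(propan-2-yl)pent-4-enal | C=C[C@@H](OCc1ccc(OC)cc1)[C@H](C(C)C)C=O
F3 | step 4 | (4R,5R,6R)-6-[(4-methoxybenzyl)oxy]-2-methyl-5-(propan-2-yl)octa-1,7-dien-4-ol | C=C[C@@H](OCc1ccc(OC)cc1)[C@H](C(C)C)[C@H](O)CC(C)=C
F4 | step 7 | (3R,4R,5R)-5-hydroxy-7-methyl-4-(propan-2-yl)octa-1,7-dien-3-yl benzoate | C=C[C@@H](OC(=O)c1ccccc1)[C@H](C(C)C)[C@H](O)CC(C)=C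
F5 | step 7 | (3R,4S,5R)-7-methyl-4-(propan-2-yl)-5-(triethylsilyloxy)octa-1,7-dien-3-yl benzoate | C=C[C@@H](OC(=O)c1ccccc1)[C@H](C(C)C)[C@H](O[Si](CC)(CC)CC)CC(C)=C
F6 | step 7 | (1R,5R,6S)-3-methyl-6-(propan-2-yl)-5-(triethylsilyloxy)cyclohex-2-en-1-yl benzoate | CC1=C[C@@H](OC(=O)c2ccccc2)[C@H](C(C)C)[C@H](O[Si](CC)(CC)CC)C1
F7 | step 7 | (1R,5R,6S)-3-methyl-6-(propan-2-yl)-5-(triethylsilyloxy)cyclohex-2-en-1-ol | CC1=C[C@@H](O)[C@H](C(C)C)[C@H](O[Si](CC)(CC)CC)C1
F8 | step 11 | ethyl (1R,2S,3R,4R,6R)-2-(tert-butyldimethylsilyloxy)-6-methyl-3-(propan-2-yl)-4-(triethylsilyloxy)bicyclo[4.1.0]heptane-7-carboxylate, C7 epimer mixture | CCOC(=O)C1[C@H]2[C@H](O[Si](C)(C)C(C)(C)C)[C@H](C(C)C)[C@H](O[Si](CC)(CC)CC)C[C@]21C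
F9 | step 11 | [(1R,2S,3R,4R,6S)-2-(tert-butyldimethylsilyloxy)-6-methyl-3-(propan-2-yl)-4-(triethylsilyloxy)bicyclo[4.1.0]heptan-7-yl]methanol, C7 epimer mixture | OCC1[C@H]2[C@H](O[Si](C)(C)C(C)(C)C)[C@H](C(C)C)[C@H](O[Si](CC)(CC)CC)C[C@]21C
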